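**Retrosynthetic overview**
1. The C5 ester goes on last, by regioselective acylation of a cis-5,6-diol; the β-hydroxyethyl ketone comes from a C1 carboxyl (MeLi, then formaldehyde aldol).
2. The C1 quaternary centre is set by late methylation of the decalin acid dianion, anti to the axial sec-butyl group; the C8 methyl comes from ketone → methylene → thermodynamic HAT hydrogenation.
3. Ring A is closed last and not by a Diels–Alder reaction: RCM forms C3=C4 after an Ireland–Claisen rearrangement forms C1–C2 with 1,3-chirality transfer from an (R)-allylic alcohol that already carries the (R)-sec-butyl group.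
4. Ring B is taken from the chiral pool: quinic acid gives an enone with both oxygens (C5, C6) in place; one flask (conjugate vinylation, then enolate alkylation) sets C4a/C8a trans and installs both the RCM handle and the Claisen ester.
5. Ring order: ring B (chiral pool) first, ring A second (Claisen, then RCM).

Assumption: (R)-2-methylbutan-1-ol is bought as the single enantiomer; intermediates use the decalin numbering of the target (C1 quaternary, C2 sec-butyl, C3=C4, C4a, C5 O-acyl, C6 OH, C7, C8 Me, C8a; β = face of H-4a) and R* = (2R,3E,5R)-5-methylhept-3-en-2-yl.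

**Route**

Step 1
Reactants: 1 D-(−)-quinic acid
Product: 2 3,4-O-isopropylidene-1,5-quinide
Conditions: Me2C(OMe)2, TsOH·H2O (cat.), acetone, reflux
Reagents that add atoms: 2,2-dimethoxypropane COC(C)(C)OC
Why: Acid-catalysed acetalisation of the only cis-diol (C3/C4) with lactonisation of the carboxyl onto the cis C5–OH gives the known bicyclic quinide acetonide without touching a stereocentre.

Step 2
Reactants: 2 3,4-O-isopropylidene-1,5-quinide
Product: 3 quinic triol acetonide (1-hydroxymethyl-1,5-diol)
Conditions: NaBH4, EtOH, 0 °C → rt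
Reagents that add atoms: none
Why: Hydride reduction of the strained, α-oxygenated γ-lactone (lactone reduction) gives the primary alcohol and frees the C5–OH, leaving the acetonide alone.

Step 3
Reactants: 3 quinic triol acetonide
Product: 4 5-hydroxy-3,4-(isopropylidenedioxy)cyclohexanone
Conditions: NaIO4, H2O (pH 6 buffer), 0 °C → rt
Reagents that add atoms: none
Why: Malaprade periodate cleavage of the only free 1,2-diol (tertiary OH/CH2OH) removes the CH2OH carbon as formaldehyde and leaves the ketone that becomes C8.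

Step 4
Reactants: 4 5-hydroxy-3,4-(isopropylidenedioxy)cyclohexanone
Product: 6 (4S,5R)-4,5-(isopropylidenedioxy)cyclohex-2-en-1-one, via mesylate 5 (not isolated)
Conditions: MsCl, Et3N, CH2Cl2, 0 °C
Reagents that add atoms: none
Why: Mesylation of the β-hydroxy ketone and in-situ E1cB elimination give the known quinic enone, whose acetonide carbons are the future C5 and C6 (both oxygens β).

Step 5
Reactants: 7 (R)-2-methylbutan-1-ol
Product: 9 (3E,5R)-5-methylhept-3-en-2-one, via (R)-2-methylbutanal 8 (not isolated)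
Conditions: TEMPO (cat.), PhI(OAc)2, CH2Cl2, rt; then Ph3P=CHCOMe, 40 °C
Reagents that add atoms: 1-(triphenylphosphoranylidene)propan-2-one CC(=O)C=P(c1ccccc1)(c1ccccc1)c1ccccc1
Why: TEMPO/PhI(OAc)2 oxidation gives the α-chiral aldehyde under non-epimerising conditions and the stabilised ylide traps it at once in an E-selective Wittig olefination.

Step 6
Reactants: 9 (3E,5R)-5-methylhept-3-en-2-one
Product: 10 (2R,3E,5R)-5-methylhept-3-en-2-ol
Conditions: (S)-Me-CBS (10 mol%), catecholborane, toluene, −78 °C
Reagents that add atoms: none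
Why: Corey–Bakshi–Shibata reduction of the methyl enone (alkenyl large, methyl small) with the (S)-oxazaborolidine gives the (2R)-allylic alcohol that later relays chirality to C2.

Step 7
Reactants: 10 (2R,3E,5R)-5-methylhept-3-en-2-ol
Product: 11 (2R,3E,5R)-5-methylhept-3-en-2-yl bromoacetate
Conditions: BrCH2COBr, pyridine, CH2Cl2, −20 °C
Reagents that add atoms: bromoacetyl bromide BrCC(Br)=O
Why: O-Acylation of the secondary allylic alcohol with the acid bromide gives the α-bromo ester that serves both as enolate electrophile and as Claisen ester.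

Step 8
Reactants: 6 (4S,5R)-4,5-(isopropylidenedioxy)cyclohex-2-en-1-one; 11 (2R,3E,5R)-5-methylhept-3-en-2-yl bromoacetate
Product: 13 keto ester (C8 ketone; 4aα-vinyl; 8aβ-CH2CO2R*; 5β,6β-acetonide), via bromomagnesium enolate 12 (not isolated)
Conditions: CH2=CHMgBr, CuBr·SMe2 (10 mol%), THF, −78 °C; then 11, DMPU, −78 → −20 °C
Reagents that add atoms: vinylmagnesium bromide C=C[Mg]Br
Why: Copper-catalysed conjugate addition of the vinyl Grignard occurs anti to the adjacent acetonide oxygen (sets C4a, vinyl α) and the regiodefined magnesium enolate is C-alkylated by the bromoacetate anti to the new vinyl group (sets C8a, trans), a tandem conjugate addition–enolate alkylation.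

Step 9
Reactants: 13 keto ester
Product: 14 methylene ester (C8=CH2; otherwise as 13)
Conditions: Zn, CH2Br2, TiCl4, THF/CH2Cl2, 0 °C → rt
Reagents that add atoms: dibromomethane BrCBr
Why: The non-basic Takai–Lombardo methylenation converts the hindered ketone chemoselectively (ester untouched, no β-alkoxide elimination) into the exocyclic alkene that becomes the C8 methyl.

Step 10
Reactants: 14 methylene ester
Product: 17 (2S,3S,4R)-2-(ring B)-4-methyl-3-[(E)-prop-1-enyl]hexanoic acid, via silyl ketene acetal 15 (not isolated), via trimethylsilyl ester 16 (not isolated)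
Conditions: LDA, THF/HMPA (4:1), −78 °C; Me3SiCl; −78 → 50 °C; 1 M HCl work-up
Reagents that add atoms: none
Why: Ireland–Claisen rearrangement through a chair transition state with all substituents equatorial: the (R)-carbinol centre and the E-alkene transfer chirality to give (S)-C2 and an E-propenyl group, and the Z(O)-enolate formed in THF/HMPA gives (S)-C1 (a centre that is reset in step 13).

Step 11
Reactants: 17 Claisen acid
Product: 18 trans-decalin acid (1α-CO2H; 2α-sec-butyl; C3=C4; 5β,6β-acetonide; C8=CH2)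
Conditions: Grubbs II (5 mol%), CH2Cl2 (5 mM), 40 °C
Reagents that add atoms: none
Why: Ring-closing metathesis between the C4a vinyl and the propenyl group (propene lost) closes ring A as the cis C3=C4 cyclohexene on the trans-diequatorial 4a,8a substituents, giving the trans-decalin; the hindered 1,1-disubstituted exocyclic alkene does not take part.

Step 12
Reactants: 18 trans-decalin acid
Product: 19 8α-methyl decalin acid
Conditions: Mn(dpm)3 (10 mol%), PhSiH3, t-BuOOH, i-PrOH, rt
Reagents that add atoms: none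
Why: Mn-catalysed hydrogen-atom-transfer hydrogenation (Mukaiyama-type, thermodynamic stereocontrol) reduces only the 1,1-disubstituted alkene via the tertiary C8 radical, and axial H delivery gives the more stable equatorial 8α-methyl (the axial epimer would be 1,3-diaxial to the C6 oxygen).

Step 13
Reactants: 19 8α-methyl decalin acid
Product: 21 1β-methyl-1α-carboxylic acid, via dilithium enediolate 20 (not isolated)
Conditions: LDA (2.5 equiv), THF/DMPU, −78 → 0 °C; MeI, −78 °C → rt; dilute HCl, 0 °C
Reagents that add atoms: iodomethane CI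
Why: Alkylation of the carboxylic acid dianion: the pseudo-axial α-sec-butyl group on C2 blocks the α face, so MeI enters from the β face and sets the quaternary centre with 1β-Me and 1α-CO2H.

Step 14
Reactants: 21 1β-methyl-1α-carboxylic acid
Product: 22 methyl ketone (1α-acetyl)
Conditions: MeLi (4 equiv), Et2O, 0 °C → rt; H2O
Reagents that add atoms: methyllithium [Li]C
Why: Methyllithium adds to the lithium carboxylate to give a stable dilithium gem-diolate that collapses to the methyl ketone only on work-up (classical acid-to-methyl-ketone conversion), so no tertiary alcohol forms.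

Step 15
Reactants: 22 methyl ketone
Product: 24 β-hydroxyethyl ketone, via lithium enolate 23 (not isolated)
Conditions: LDA, THF, −78 °C; CH2O (g), −78 °C; H2O
Reagents that add atoms: formaldehyde C=O
Why: The ketone can enolise only towards its methyl group, and aldol addition of this lithium enolate to monomeric formaldehyde (hydroxymethylation) gives the 3-hydroxypropanoyl side chain.

Step 16
Reactants: 24 β-hydroxyethyl ketone
Product: 25 primary TBDPS ether
Conditions: TBDPSCl, imidazole, DMF, rt
Reagents that add atoms: tert-butyl(chloro)diphenylsilane CC(C)(C)[Si](Cl)(c1ccccc1)c1ccccc1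
Why: Silylation of the primary alcohol with a robust TBDPS group that survives the acidic acetonide removal and is cleaved last by fluoride.

Step 17
Reactants: 25 primary TBDPS ether
Product: 26 cis-5β,6β-diol
Conditions: AcOH/H2O (4:1), 45 °C
Reagents that add atoms: none
Why: Mild aqueous acid hydrolysis of the acetonide frees the cis-diol (equatorial C5–OH, axial C6–OH) while the TBDPS ether and the β-silyloxy ketone survive.

Step 18
Reactants: 27 tert-butyl acetoacetate
Product: 28 tert-butyl (E)-3-(trifluoromethylsulfonyloxy)but-2-enoate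
Conditions: Tf2O, aq. Me4NOH, hexanes, 5 °C
Reagents that add atoms: trifluoromethanesulfonic anhydride O=S(=O)(OS(=O)(=O)C(F)(F)F)C(F)(F)F
Why: Frantz-type enol triflation of the β-keto ester: the non-chelated tetramethylammonium enolate gives the (E)-enol triflate (triflate trans to the ester), which fixes the later alkene geometry.

Step 19
Reactants: 28 tert-butyl (E)-3-(trifluoromethylsulfonyloxy)but-2-enoate
Product: 29 1-tert-butyl 5-methyl (E)-3-methylpent-2-enedioate
Conditions: BrCH2CO2Me, Zn (activated), THF, rt; then 28, Pd(PPh3)4 (5 mol%), THF, 45 °C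
Reagents that add atoms: methyl bromoacetate COC(=O)CBr
Why: Palladium-catalysed Negishi-type coupling of the Reformatsky reagent with the enol triflate proceeds with retention, so CH2CO2Me ends trans to the tert-butyl ester (E-3-methylglutaconate) with the two esters differentiated.

Step 20
Reactants: 29 1-tert-butyl 5-methyl (E)-3-methylpent-2-enedioate
Product: 30 (E)-5-methoxy-3-methyl-5-oxopent-2-enoic acid
Conditions: TFA, CH2Cl2, 0 °C → rt
Reagents that add atoms: none
Why: Acidolysis of the tert-butyl ester (loss of isobutene) frees the conjugated acid and keeps the methyl ester, with no base present that could scramble the alkene geometry.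

Step 21
Reactants: 26 cis-5β,6β-diol; 30 (E)-5-methoxy-3-methyl-5-oxopent-2-enoic acid
Product: 33 O-TBDPS-tandyukisin B, via acid chloride 31 (not isolated), via dibutylstannylene acetal 32 (not isolated)
Conditions: 30, Me2C=C(Cl)NMe2, CH2Cl2, 0 °C; separately 26, Bu2SnO, toluene, reflux (−H2O); combine, 0 °C → rt
Reagents that add atoms: none
Why: The acid is converted into its chloride under neutral conditions (Ghosez reagent) and the dibutylstannylene acetal of the cis-diol is acylated selectively at the equatorial oxygen (C5) without added base (stannylene-mediated regioselective acylation), so the axial C6–OH stays free and the E-alkene is not isomerised.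

Step 22
Reactants: 33 O-TBDPS-tandyukisin B
Product: 34 tandyukisin B
Conditions: HF·pyridine, pyridine/THF, 0 °C → rt
Reagents that add atoms: none
Why: Fluoride cleavage of the primary TBDPS ether under buffered, slightly acidic conditions leaves both esters, the β-hydroxy ketone and the cis-hydroxy ester (no acyl migration) intact and gives the target.

**Compound list**

1 | D-(−)-quinic acid | O[C@@]1(C(O)=O)C[C@@H](O)[C@@H](O)[C@H](O)C1 | starting material
2 | 3,4-O-isopropylidene-1,5-quinide | O[C@@]12C[C@H]3OC(C)(C)O[C@H]3[C@@H](C1)OC2=O | intermediate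
3 | quinic triol acetonide (1-hydroxymethyl-1,5-diol) | OC[C@]1(O)C[C@H]2OC(C)(C)O[C@H]2[C@H](O)C1 | intermediate
4 | 5-hydroxy-3,4-(isopropylidenedioxy)cyclohexanone | O=C1C[C@H]2OC(C)(C)O[C@H]2[C@H](O)C1 | intermediate
5 | mesylate of 4 | O=C1C[C@H]2OC(C)(C)O[C@H]2[C@H](OS(C)(=O)=O)C1 | intermediate
6 | (4S,5R)-4,5-(isopropylidenedioxy)cyclohex-2-en-1-one | O=C1C=C[C@@H]2OC(C)(C)O[C@@H]2C1 | intermediate
7 | (R)-2-methylbutan-1-ol | CC[C@@H](C)CO | starting material
8 | (R)-2-methylbutanal | CC[C@@H](C)C=O | intermediate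
9 | (3E,5R)-5-methylhept-3-en-2-one | CC[C@@H](C)/C=C/C(C)=O | intermediate
10 | (2R,3E,5R)-5-methylhept-3-en-2-ol | CC[C@@H](C)/C=C/[C@@H](C)O | intermediate
11 | (2R,3E,5R)-5-methylhept-3-en-2-yl bromoacetate | CC[C@@H](C)/C=C/[C@@H](C)OC(=O)CBr | intermediate
12 | bromomagnesium enolate of the 4aα-vinyl ketone | C=C[C@H]1[C@@H]2OC(C)(C)O[C@@H]2CC(O[Mg]Br)=C1 | intermediate
13 | keto ester (C8 ketone; 4aα-vinyl; 8aβ-CH2CO2R*; 5β,6β-acetonide) | C=C[C@H]1[C@@H]2OC(C)(C)O[C@@H]2CC(=O)[C@@H]1CC(=O)O[C@H](C)/C=C/[C@H](C)CC | intermediate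
14 | methylene ester (C8=CH2) | C=C[C@H]1[C@@H]2OC(C)(C)O[C@@H]2CC(=C)[C@@H]1CC(=O)O[C@H](C)/C=C/[C@H](C)CC | intermediate
15 | (Z)-O-trimethylsilyl ketene acetal of 14 | C=C[C@H]1[C@@H]2OC(C)(C)O[C@@H]2CC(=C)[C@@H]1/C=C(\O[Si](C)(C)C)O[C@H](C)/C=C/[C@H](C)CC | intermediate
16 | trimethylsilyl ester of 17 | C=C[C@H]1[C@@H]2OC(C)(C)O[C@@H]2CC(=C)[C@@H]1[C@@H](C(=O)O[Si](C)(C)C)[C@H](/C=C/C)[C@H](C)CC | intermediate
17 | (2S,3S,4R)-2-(ring B)-4-methyl-3-[(E)-prop-1-enyl]hexanoic acid | C=C[C@H]1[C@@H]2OC(C)(C)O[C@@H]2CC(=C)[C@@H]1[C@@H](C(O)=O)[C@H](/C=C/C)[C@H](C)CC | intermediate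
18 | trans-decalin acid (1α-CO2H; 2α-sec-butyl; C3=C4; 5β,6β-acetonide; C8=CH2) | CC[C@@H](C)[C@H]1C=C[C@H]2[C@@H]3OC(C)(C)O[C@@H]3CC(=C)[C@@H]2[C@H]1C(O)=O | intermediate
19 | 8α-methyl decalin acid | CC[C@@H](C)[C@H]1C=C[C@H]2[C@@H]3OC(C)(C)O[C@@H]3C[C@@H](C)[C@@H]2[C@H]1C(O)=O | intermediate
20 | dilithium enediolate of 19 | CC[C@@H](C)[C@H]1C=C[C@H]2[C@@H]3OC(C)(C)O[C@@H]3C[C@@H](C)[C@@H]2C1=C(O[Li])O[Li] | intermediate
21 | 1β-methyl-1α-carboxylic acid | CC[C@@H](C)[C@H]1C=C[C@H]2[C@@H]3OC(C)(C)O[C@@H]3C[C@@H](C)[C@@H]2[C@@]1(C)C(O)=O | intermediate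
22 | methyl ketone (1α-acetyl) | CC[C@@H](C)[C@H]1C=C[C@H]2[C@@H]3OC(C)(C)O[C@@H]3C[C@@H](C)[C@@H]2[C@@]1(C)C(C)=O | intermediate
23 | lithium enolate of 22 | CC[C@@H](C)[C@H]1C=C[C@H]2[C@@H]3OC(C)(C)O[C@@H]3C[C@@H](C)[C@@H]2[C@@]1(C)C(O[Li])=C | intermediate
24 | β-hydroxyethyl ketone (5,6-acetonide) | CC[C@@H](C)[C@H]1C=C[C@H]2[C@@H]3OC(C)(C)O[C@@H]3C[C@@H](C)[C@@H]2[C@@]1(C)C(=O)CCO | intermediate
25 | primary TBDPS ether of 24 | CC[C@@H](C)[C@H]1C=C[C@H]2[C@@H]3OC(C)(C)O[C@@H]3C[C@@H](C)[C@@H]2[C@@]1(C)C(=O)CCO[Si](c1ccccc1)(c1ccccc1)C(C)(C)C | intermediate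
26 | cis-5β,6β-diol | CC[C@@H](C)[C@H]1C=C[C@H]2[C@H](O)[C@H](O)C[C@@H](C)[C@@H]2[C@@]1(C)C(=O)CCO[Si](c1ccccc1)(c1ccccc1)C(C)(C)C | intermediate
27 | tert-butyl acetoacetate | CC(=O)CC(=O)OC(C)(C)C | starting material
28 | tert-butyl (E)-3-(trifluoromethylsulfonyloxy)but-2-enoate | C/C(OS(=O)(=O)C(F)(F)F)=C\C(=O)OC(C)(C)C | intermediate
29 | 1-tert-butyl 5-methyl (E)-3-methylpent-2-enedioate | COC(=O)C/C(C)=C/C(=O)OC(C)(C)C | intermediate
30 | (E)-5-methoxy-3-methyl-5-oxopent-2-enoic acid | COC(=O)C/C(C)=C/C(O)=O | intermediate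
31 | acid chloride of 30 | COC(=O)C/C(C)=C/C(Cl)=O | intermediate
32 | dibutylstannylene acetal of 26 | CC[C@@H](C)[C@H]1C=C[C@H]2[C@@H]3O[Sn](CCCC)(CCCC)O[C@@H]3C[C@@H](C)[C@@H]2[C@@]1(C)C(=O)CCO[Si](c1ccccc1)(c1ccccc1)C(C)(C)C | intermediate
33 | O-TBDPS-tandyukisin B | CC[C@@H](C)[C@H]1C=C[C@H]2[C@H](OC(=O)/C=C(\C)CC(=O)OC)[C@H](O)C[C@@H](C)[C@@H]2[C@@]1(C)C(=O)CCO[Si](c1ccccc1)(c1ccccc1)C(C)(C)C | intermediate
34 | tandyukisin B | CC[C@@H](C)[C@H]1C=C[C@H]2[C@H](OC(=O)/C=C(\C)CC(=O)OC)[C@H](O)C[C@@H](C)[C@@H]2[C@@]1(C)C(=O)CCO | target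

**Counts and risks**

Total step count: 22. Longest linear sequence: 16 steps (steps 1–4, 8–17, 21 and 22, from quinic acid).

Steps most likely to fail:

Step 8. The one-pot vinylation/alkylation uses a hindered, base-sensitive bromoacetate; enolate equilibration could cause β-alkoxide loss, and the electrophile could be attacked at its ester or allylic position. The fallback sets out from 6. The conjugate addition is run with Me3SiCl and stopped at the trimethylsilyl enol ether F1. The lithium enolate is regenerated from F1 with MeLi and alkylated with the small electrophile methyl bromoacetate to give the keto methyl ester F2. Lombardo methylenation gives the methylene methyl ester F3, and LiOH saponification gives the ring-B acetic acid F4. DCC/DMAP esterification of F4 with alcohol 10 comes back to the route at 14.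

Step 13. The enediolate of 19 is strained against the peri 8α-methyl group, so deprotonation or C-methylation at this neopentyl position may be slow or unselective. The fallback sets out from 19. The acid is converted (CDI, then NH3) into the primary amide F5 and dehydrated (TFAA, pyridine) to the nitrile F6. The small ketene-iminate anion of F6 (LDA) is methylated by MeI from the same β face to give the quaternary nitrile F7. MeLi addition and mild hydrolysis of the ketimine give the methyl ketone 22, where the route is rejoined (step 14 is then skipped).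

Step 21. Acylation could occur at C6 as well, or the glutaconyl chloride could lose its E geometry. The fallback sets out from 26. HC(OMe)3/PPTS gives the cyclic 5,6-orthoformate F8, and its mild aqueous acid opening gives the axial 6-O-formate F9 with the C5–OH free. F9 is acylated at C5 with acid chloride 31 (2,6-lutidine, −20 °C) to give the 5-O-acyl-6-O-formate F10. Selective methanolysis of the formate (KHCO3, MeOH, 0 °C) comes back to the route at 33.

**Further compounds**

F1 | step 8 | trimethylsilyl enol ether of the 4aα-vinyl ketone | C=C[C@H]1[C@@H]2OC(C)(C)O[C@@H]2CC(O[Si](C)(C)C)=C1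
F2 | step 8 | keto methyl ester (methyl analogue of 13) | C=C[C@H]1[C@@H]2OC(C)(C)O[C@@H]2CC(=O)[C@@H]1CC(=O)OC
F3 | step 8 | methylene methyl ester (methyl analogue of 14) | C=C[C@H]1[C@@H]2OC(C)(C)O[C@@H]2CC(=C)[C@@H]1CC(=O)OC
F4 | step 8 | ring-B acetic acid (acid of 14) | C=C[C@H]1[C@@H]2OC(C)(C)O[C@@H]2CC(=C)[C@@H]1CC(O)=O
F5 | step 13 | primary amide of 19 | CC[C@@H](C)[C@H]1C=C[C@H]2[C@@H]3OC(C)(C)O[C@@H]3C[C@@H](C)[C@@H]2[C@H]1C(N)=O
F6 | step 13 | nitrile (1α-cyano analogue of 19) | CC[C@@H](C)[C@H]1C=C[C@H]2[C@@H]3OC(C)(C)O[C@@H]3C[C@@H](C)[C@@H]2[C@H]1C#N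
F7 | step 13 | quaternary nitrile (1β-methyl-1α-cyano) | CC[C@@H](C)[C@H]1C=C[C@H]2[C@@H]3OC(C)(C)O[C@@H]3C[C@@H](C)[C@@H]2[C@@]1(C)C#N
F8 | step 21 | cyclic 5,6-orthoformate of 26 | CC[C@@H](C)[C@H]1C=C[C@H]2[C@@H]3OC(OC)O[C@@H]3C[C@@H](C)[C@@H]2[C@@]1(C)C(=O)CCO[Si](c1ccccc1)(c1ccccc1)C(C)(C)C
F9 | step 21 | 6-O-formate of 26 (C5–OH free) | CC[C@@H](C)[C@H]1C=C[C@H]2[C@H](O)[C@H](OC=O)C[C@@H](C)[C@@H]2[C@@]1(C)C(=O)CCO[Si](c1ccccc1)(c1ccccc1)C(C)(C)C
F10 | step 21 | 5-O-acyl-6-O-formate (6-O-formate of 33) | CC[C@@H](C)[C@H]1C=C[C@H]2[C@H](OC(=O)/C=C(\C)CC(=O)OC)[C@H](OC=O)C[C@@H](C)[C@@H]2[C@@]1(C)C(=O)CCO[Si](c1ccccc1)(c1ccccc1)C(C)(C)C
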